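**Retrosynthetic overview**

1. The depside ester bond (ring B carboxyl carbon to the 4‑oxygen of ring A) is cut last. This gives acid 17 and phenol 19, which are the same ring in two protection states, since 19 is made from 17.
2. Acid 17 goes back through pentyl ketone 15 (Weinreb amide 13 plus pentylmagnesium bromide 14) to the homophthalate diester 11, of which only the arylacetate ester is elaborated.
3. Feature: in each ring the carboxyl carbon on C1 and the benzylic CH2 of the 2‑oxoheptyl chain on C6 are ortho neighbours on a benzene ring with oxygens on C2 and C4. Both aryl–carbon bonds are cut at once, to 3,5‑bis(benzyloxy)benzyne 9 (from silyl triflate 7) and dimethyl malonate 8.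
4. Silyl triflate 7 comes from 3,5‑bis(benzyloxy)phenol 1 by carbamate‑directed ortho‑silylation and triflation.
5. No ring is formed in the route: both benzene rings are carried in from 1, rings A and B from the same batch of 11. The target has no stereocentre.

Key step: step 4

Remark on the chemistry: ring A is the benzoic acid ring and ring B the acyl ring of the depside; in each ring C1 is the carbon that bears the carboxyl carbon.

**Route**

Step 1
Reactants: 1 3,5-bis(benzyloxy)phenol
Product: 2 3,5-bis(benzyloxy)phenyl N-isopropylcarbamate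
Conditions: i-PrNCO, Et3N (cat.), CH2Cl2, rt
Reagents that add atoms: isopropyl isocyanate, CC(C)N=C=O
Why: Amine-catalysed addition of the phenol O–H across the isocyanate (carbamoylation) should give the secondary carbamate, which serves as the directing group of step 2 and can later be removed under mild base.

Step 2
Reactants: 2 3,5-bis(benzyloxy)phenyl N-isopropylcarbamate
Product: 5 3,5-bis(benzyloxy)-2-(trimethylsilyl)phenyl N-isopropylcarbamate, via N-silyl carbamate 3 (not isolated), via C-silylated N-silyl carbamate 4 (not isolated)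
Conditions: TBSOTf, TMEDA, Et2O, 0 °C to rt; then n-BuLi, TMEDA, −78 °C; Me3SiCl, −78 °C to rt; aq. NaHSO4
Reagents that add atoms: chlorotrimethylsilane, C[Si](C)(C)Cl; tert-butyldimethylsilyl triflate, CC(C)(C)[Si](C)(C)OS(=O)(=O)C(F)(F)F (its silyl group stays only in 3 and 4)
Why: In situ N-silylation masks the carbamate N–H, and directed ortho-metalation then takes place at the ring carbon between the carbamate oxygen and a benzyloxy oxygen (the two such carbons are equivalent by symmetry), which at −78 °C should outrun deprotonation of the benzylic OCH2 groups and of the position between the two benzyloxy groups; Me3SiCl traps the anion and the N–Si bond is lost on aqueous work-up.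

Step 3
Reactants: 5 3,5-bis(benzyloxy)-2-(trimethylsilyl)phenyl N-isopropylcarbamate
Product: 7 3,5-bis(benzyloxy)-2-(trimethylsilyl)phenyl trifluoromethanesulfonate, via silyl phenol 6 (not isolated)
Conditions: DBU, Et2NH, MeCN, 40 °C; then PhNTf2, rt
Reagents that add atoms: N-phenylbis(trifluoromethanesulfonimide), O=S(=O)(N(c1ccccc1)S(=O)(=O)C(F)(F)F)C(F)(F)F
Why: DBU should induce E1cB loss of isopropyl isocyanate from the secondary carbamate (scavenged by Et2NH as a urea), and the phenoxide of 6 is O-sulfonylated in the same flask by PhNTf2, so the protodesilylation-prone ortho-silyl phenol is never isolated.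

Step 4
Reactants: 7 3,5-bis(benzyloxy)-2-(trimethylsilyl)phenyl trifluoromethanesulfonate; 8 dimethyl malonate (in excess)
Product: 11 dimethyl 3,5-bis(benzyloxy)homophthalate [methyl 2,4-bis(benzyloxy)-6-(2-methoxy-2-oxoethyl)benzoate], via aryne 9 (not isolated), via benzocyclobutenoxide 10 (not isolated)
Conditions: KF, 18-crown-6, THF, rt
Reagents that add atoms: none
Why: Fluoride attacks silicon in 7 and triflate leaves to give aryne 9; the malonate anion adds to 9, the aryl anion so formed attacks the adjacent ester carbonyl to give the four-membered alkoxide 10, and 10 opens by C–C cleavage to the stabilised arylacetate anion, which is protonated by fresh malonate and so carries the chain. The closest known reaction type is the insertion of arynes into the C–C sigma bond of malonates and beta-keto esters (aryne acyl-alkylation). No ring of 11 is closed; the transient cyclobutene ring of 10 forms by 4-exo-trig attack of the aryl anion on the ester carbonyl and is opened again in the same flask. No stereocentre remains in 11, the two in 10 being destroyed on ring opening. The step needs regioselective addition: the benzyloxy group next to the triple bond withdraws electron density inductively and distorts the aryne, so the carbanion should add at the aryne carbon remote from it (the former C–OTf carbon) and the negative charge should develop beside oxygen, which puts CO2Me between OBn and the carbon bearing CH2CO2Me; the symmetric malonate leaves no choice of migrating acyl group. An excess of 8 should keep the acidic CH2 of 11 from capturing a second aryne.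

Step 5
Reactants: 11 dimethyl 3,5-bis(benzyloxy)homophthalate
Product: 12 2-[3,5-bis(benzyloxy)-2-(methoxycarbonyl)phenyl]acetic acid
Conditions: LiOH (1.1 equiv), THF/H2O, 0 °C to rt; then aq. HCl
Reagents that add atoms: lithium hydroxide (aqueous), [Li+].[OH-]
Why: Saponification should be selective for the unhindered arylacetate ester, because the benzoate carbonyl is shielded on both sides (OBn and CH2R) against tetrahedral attack by hydroxide.

Step 6
Reactants: 12 2-[3,5-bis(benzyloxy)-2-(methoxycarbonyl)phenyl]acetic acid
Product: 13 methyl 2,4-bis(benzyloxy)-6-{2-[methoxy(methyl)amino]-2-oxoethyl}benzoate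
Conditions: CDI, THF, rt; then MeNHOMe·HCl, rt
Reagents that add atoms: N,O-dimethylhydroxylamine hydrochloride, CNOC.Cl
Why: Activation of the acid as its acyl imidazolide followed by amidation (Weinreb amide formation) proceeds without strong base, so the hindered methyl benzoate and the benzyl ethers are untouched.

Step 7
Reactants: 13 methyl 2,4-bis(benzyloxy)-6-{2-[methoxy(methyl)amino]-2-oxoethyl}benzoate; 14 pentylmagnesium bromide
Product: 15 methyl 2,4-bis(benzyloxy)-6-(2-oxoheptyl)benzoate
Conditions: THF, −20 to 0 °C; aq. NH4Cl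
Reagents that add atoms: none
Why: Weinreb ketone synthesis: the N-methoxy group holds magnesium in the adduct until work-up so that only one pentyl group is added, the doubly ortho-substituted methyl benzoate is too hindered to compete at this temperature, and a modest excess of 14 covers partial enolisation of the ArCH2 position.

Step 8
Reactants: 15 methyl 2,4-bis(benzyloxy)-6-(2-oxoheptyl)benzoate
Product: 16 methyl 2,4-bis(benzyloxy)-6-[(2-pentyl-1,3-dioxolan-2-yl)methyl]benzoate
Conditions: TMSOCH2CH2OTMS, TMSOTf (cat.), CH2Cl2, −78 to −20 °C; pyridine quench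
Reagents that add atoms: 1,2-bis(trimethylsilyloxy)ethane, C[Si](C)(C)OCCO[Si](C)(C)C
Why: Noyori ketalisation under aprotic silyl triflate catalysis at low temperature should convert the ketone into the dioxolane without the protic acid and heat that would favour cyclisation of the keto ester to an isocoumarin.

Step 9
Reactants: 16 methyl 2,4-bis(benzyloxy)-6-[(2-pentyl-1,3-dioxolan-2-yl)methyl]benzoate
Product: 17 2,4-bis(benzyloxy)-6-[(2-pentyl-1,3-dioxolan-2-yl)methyl]benzoic acid
Conditions: KOH, DMSO/H2O, 90 °C; then cold aq. HCl to pH 4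
Reagents that add atoms: potassium hydroxide, [K+].[OH-]
Why: Saponification of the hindered benzoate with poorly solvated hydroxide in aqueous DMSO is a standard answer to di-ortho-substituted esters; benzyl ethers and the dioxolane are stable to base, the ketal blocks enolate cyclisation onto the ester, and acidification only to pH 4 in the cold spares the ketal.

Step 10
Reactants: 17 2,4-bis(benzyloxy)-6-[(2-pentyl-1,3-dioxolan-2-yl)methyl]benzoic acid (the part of the material destined for ring A)
Product: 18 2,4-dihydroxy-6-[(2-pentyl-1,3-dioxolan-2-yl)methyl]benzoic acid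
Conditions: H2 (1 atm), Pd/C, EtOAc, rt
Reagents that add atoms: none
Why: Catalytic hydrogenolysis cleaves both aryl benzyl ethers under neutral conditions at room temperature, where the dioxolane is inert and the dihydroxybenzoic acid should not decarboxylate; the crude acid is taken on at once.

Step 11
Reactants: 18 2,4-dihydroxy-6-[(2-pentyl-1,3-dioxolan-2-yl)methyl]benzoic acid
Product: 19 benzyl 2,4-dihydroxy-6-[(2-pentyl-1,3-dioxolan-2-yl)methyl]benzoate
Conditions: BnBr (1.05 equiv), KHCO3, DMF, rt
Reagents that add atoms: benzyl bromide, BrCc1ccccc1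
Why: Carboxylate O-alkylation (SN2) is selective because hydrogencarbonate deprotonates only the carboxylic acid and not the phenols, and SN2 attack of the carboxylate on benzyl bromide is not slowed by the two ortho substituents.

Step 12
Reactants: 17 2,4-bis(benzyloxy)-6-[(2-pentyl-1,3-dioxolan-2-yl)methyl]benzoic acid; 19 benzyl 2,4-dihydroxy-6-[(2-pentyl-1,3-dioxolan-2-yl)methyl]benzoate
Product: 20 benzyl 4-({2,4-bis(benzyloxy)-6-[(2-pentyl-1,3-dioxolan-2-yl)methyl]benzoyl}oxy)-2-hydroxy-6-[(2-pentyl-1,3-dioxolan-2-yl)methyl]benzoate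
Conditions: DCC, DMAP (cat.), CH2Cl2, 0 °C to rt
Reagents that add atoms: none
Why: Steglich esterification under non-acidic conditions keeps both ketals, and acylation should occur at the 4-OH of 19 because the 2-OH is hydrogen-bonded to the benzyl ester carbonyl and flanked by it, while the ketal in 17 prevents enol-lactonisation of the activated acid.

Step 13
Reactants: 20 the bis-ketal depside
Product: 21 benzyl 4-{[2,4-bis(benzyloxy)-6-(2-oxoheptyl)benzoyl]oxy}-2-hydroxy-6-(2-oxoheptyl)benzoate
Conditions: 1 M aq. HCl, THF, rt
Reagents that add atoms: water, O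
Why: Acid-catalysed ketal hydrolysis in dilute aqueous acid at room temperature should free both dialkyl ketones while the aryl ester, benzyl ester and benzyl ethers survive; it is placed before the hydrogenolysis so that the last step is neutral, and is stopped at full conversion to limit acid-promoted enol-lactonisation.

Step 14
Reactants: 21 benzyl 4-{[2,4-bis(benzyloxy)-6-(2-oxoheptyl)benzoyl]oxy}-2-hydroxy-6-(2-oxoheptyl)benzoate
Product: 22 4-{[2,4-dihydroxy-6-(2-oxoheptyl)benzoyl]oxy}-2-hydroxy-6-(2-oxoheptyl)benzoic acid (target)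
Conditions: H2 (1 atm), Pd/C, EtOAc, rt
Reagents that add atoms: none
Why: Catalytic hydrogenolysis removes the benzyl ester and both benzyl ethers in one neutral operation, under which the aryl ester link and the non-conjugated dialkyl ketones are not reduced, so the acid- and base-sensitive keto depside is released without further reagents.

**Compound list**

1 | 3,5-bis(benzyloxy)phenol | Oc1cc(OCc2ccccc2)cc(OCc2ccccc2)c1 | starting material
2 | 3,5-bis(benzyloxy)phenyl N-isopropylcarbamate | CC(C)NC(=O)Oc1cc(OCc2ccccc2)cc(OCc2ccccc2)c1 | intermediate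
3 | 3,5-bis(benzyloxy)phenyl N-(tert-butyldimethylsilyl)-N-isopropylcarbamate | CC(C)N([Si](C)(C)C(C)(C)C)C(=O)Oc1cc(OCc2ccccc2)cc(OCc2ccccc2)c1 | intermediate (not isolated)
4 | 3,5-bis(benzyloxy)-2-(trimethylsilyl)phenyl N-(tert-butyldimethylsilyl)-N-isopropylcarbamate | CC(C)N([Si](C)(C)C(C)(C)C)C(=O)Oc1cc(OCc2ccccc2)cc(OCc2ccccc2)c1[Si](C)(C)C | intermediate (not isolated)
5 | 3,5-bis(benzyloxy)-2-(trimethylsilyl)phenyl N-isopropylcarbamate | CC(C)NC(=O)Oc1cc(OCc2ccccc2)cc(OCc2ccccc2)c1[Si](C)(C)C | intermediate
6 | 3,5-bis(benzyloxy)-2-(trimethylsilyl)phenol (formed as its DBU-H phenoxide) | C[Si](C)(C)c1c(O)cc(OCc2ccccc2)cc1OCc1ccccc1 | intermediate (not isolated)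
7 | 3,5-bis(benzyloxy)-2-(trimethylsilyl)phenyl trifluoromethanesulfonate | C[Si](C)(C)c1c(OS(=O)(=O)C(F)(F)F)cc(OCc2ccccc2)cc1OCc1ccccc1 | intermediate
8 | dimethyl malonate | COC(=O)CC(=O)OC | starting material
9 | 3,5-bis(benzyloxy)benzyne | C1#CC(OCc2ccccc2)=CC(OCc2ccccc2)=C1 | intermediate (not isolated)
10 | potassium benzocyclobutenoxide (methyl 3,5-bis(benzyloxy)-2-methoxy-2-oxidobenzocyclobutene-1-carboxylate, ring fusion carbons C2a/C6a) | COC(=O)C1c2cc(OCc3ccccc3)cc(OCc3ccccc3)c2C1([O-])OC.[K+] | intermediate (not isolated)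
11 | dimethyl 3,5-bis(benzyloxy)homophthalate | COC(=O)Cc1cc(OCc2ccccc2)cc(OCc2ccccc2)c1C(=O)OC | intermediate
12 | 2-[3,5-bis(benzyloxy)-2-(methoxycarbonyl)phenyl]acetic acid | COC(=O)c1c(OCc2ccccc2)cc(OCc2ccccc2)cc1CC(=O)O | intermediate
13 | methyl 2,4-bis(benzyloxy)-6-{2-[methoxy(methyl)amino]-2-oxoethyl}benzoate | COC(=O)c1c(OCc2ccccc2)cc(OCc2ccccc2)cc1CC(=O)N(C)OC | intermediate
14 | pentylmagnesium bromide | CCCCC[Mg]Br | starting material
15 | methyl 2,4-bis(benzyloxy)-6-(2-oxoheptyl)benzoate | CCCCCC(=O)Cc1cc(OCc2ccccc2)cc(OCc2ccccc2)c1C(=O)OC | intermediate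
16 | methyl 2,4-bis(benzyloxy)-6-[(2-pentyl-1,3-dioxolan-2-yl)methyl]benzoate | CCCCCC1(Cc2cc(OCc3ccccc3)cc(OCc3ccccc3)c2C(=O)OC)OCCO1 | intermediate
17 | 2,4-bis(benzyloxy)-6-[(2-pentyl-1,3-dioxolan-2-yl)methyl]benzoic acid | CCCCCC1(Cc2cc(OCc3ccccc3)cc(OCc3ccccc3)c2C(=O)O)OCCO1 | intermediate
18 | 2,4-dihydroxy-6-[(2-pentyl-1,3-dioxolan-2-yl)methyl]benzoic acid | CCCCCC1(Cc2cc(O)cc(O)c2C(=O)O)OCCO1 | intermediate
19 | benzyl 2,4-dihydroxy-6-[(2-pentyl-1,3-dioxolan-2-yl)methyl]benzoate | CCCCCC1(Cc2cc(O)cc(O)c2C(=O)OCc2ccccc2)OCCO1 | intermediate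
20 | benzyl 4-({2,4-bis(benzyloxy)-6-[(2-pentyl-1,3-dioxolan-2-yl)methyl]benzoyl}oxy)-2-hydroxy-6-[(2-pentyl-1,3-dioxolan-2-yl)methyl]benzoate | CCCCCC1(Cc2cc(OC(=O)c3c(OCc4ccccc4)cc(OCc4ccccc4)cc3CC3(CCCCC)OCCO3)cc(O)c2C(=O)OCc2ccccc2)OCCO1 | intermediate
21 | benzyl 4-{[2,4-bis(benzyloxy)-6-(2-oxoheptyl)benzoyl]oxy}-2-hydroxy-6-(2-oxoheptyl)benzoate | CCCCCC(=O)Cc1cc(OC(=O)c2c(OCc3ccccc3)cc(OCc3ccccc3)cc2CC(=O)CCCCC)cc(O)c1C(=O)OCc1ccccc1 | intermediate
22 | 4-{[2,4-dihydroxy-6-(2-oxoheptyl)benzoyl]oxy}-2-hydroxy-6-(2-oxoheptyl)benzoic acid | CCCCCC(=O)Cc1cc(OC(=O)c2c(O)cc(O)cc2CC(=O)CCCCC)cc(O)c1C(=O)O | target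

**Step count**

Total steps: 14. Longest linear sequence: 14 steps (1 to 22), because both coupling partners share steps 1 to 9 and phenol 19 is made from acid 17.

**Steps most likely to fail**

Step 4 (key step). The aryl anion may be protonated before it closes onto the ester, which gives plain alpha-arylation of the malonate. The acidic CH2 of the product may add to a second aryne. The carbanion may also add with the reverse orientation. The fallback leaves the aryne and builds the same vicinal pair by electrophilic formylation; it sets out from 1 and comes back at 11. Phenol 1 is triflated (Tf2O, pyridine, CH2Cl2, 0 °C) to 3,5-bis(benzyloxy)phenyl trifluoromethanesulfonate F1. Palladium-catalysed alpha-arylation of dimethyl malonate 8 (Pd(OAc)2, 2-(di-tert-butylphosphino)biphenyl, K3PO4, toluene, 90 °C) gives dimethyl 2-[3,5-bis(benzyloxy)phenyl]malonate F2. Krapcho dealkoxycarbonylation (LiCl, wet DMSO, 140 °C) gives methyl 2-[3,5-bis(benzyloxy)phenyl]acetate F3. Vilsmeier–Haack formylation (POCl3, DMF) should go to the ring carbon ortho to the CH2 group and para to a benzyloxy group; the two such carbons are equivalent and the carbon between the two benzyloxy groups is more crowded. This gives methyl 2-[3,5-bis(benzyloxy)-2-formylphenyl]acetate F4. Pinnick oxidation (NaClO2, NaH2PO4, 2-methyl-2-butene, t-BuOH/H2O) gives 2,4-bis(benzyloxy)-6-(2-methoxy-2-oxoethyl)benzoic acid F5, and methylation (MeI, K2CO3, DMF) returns to 11.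

Step 12. Acyl transfer from the doubly ortho-substituted acid may be slow, so the carbodiimide-activated acid may rearrange to an N-acylurea. The chelated 2-OH may be acylated as well, or a ketal oxygen may trap the activated acyl group. The fallback uses a discrete acyl chloride and a preformed phenoxide in place of in situ activation; it sets out from 17 (with 19) and comes back at 20. Acid 17 is treated with 1-chloro-N,N,2-trimethylprop-1-en-1-amine (CH2Cl2, 0 °C), a neutral chlorinating agent that releases no HCl, to give 2,4-bis(benzyloxy)-6-[(2-pentyl-1,3-dioxolan-2-yl)methyl]benzoyl chloride F6. F6 is added cold to 19 and K2CO3 in acetone, where only the more acidic, non-chelated 4-OH is deprotonated, to give 20.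

Step 2. n-BuLi may deprotonate a benzylic OCH2 group, which leads to Wittig rearrangement, or lithiate between the two benzyloxy groups instead of next to the carbamate. The fallback replaces deprotonation by halogen–metal exchange; it sets out from 1 and comes back at 7. Bromination of 1 ortho to the free hydroxyl (NBS, CH2Cl2, −78 °C) gives 3,5-bis(benzyloxy)-2-bromophenol F7. O-Silylation (hexamethyldisilazane, THF, reflux) gives [3,5-bis(benzyloxy)-2-bromophenoxy]trimethylsilane F8. n-BuLi (THF, −78 °C) effects bromine–lithium exchange, which is much faster than benzylic deprotonation, and the 1,3 O-to-C silyl shift (retro-Brook rearrangement) gives the lithium salt of 6, which is trapped with Tf2O to give 7.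

**Further compounds**

F1 | step 4 | 3,5-bis(benzyloxy)phenyl trifluoromethanesulfonate | O=S(=O)(Oc1cc(OCc2ccccc2)cc(OCc2ccccc2)c1)C(F)(F)F
F2 | step 4 | dimethyl 2-[3,5-bis(benzyloxy)phenyl]malonate | COC(=O)C(C(=O)OC)c1cc(OCc2ccccc2)cc(OCc2ccccc2)c1
F3 | step 4 | methyl 2-[3,5-bis(benzyloxy)phenyl]acetate | COC(=O)Cc1cc(OCc2ccccc2)cc(OCc2ccccc2)c1
F4 | step 4 | methyl 2-[3,5-bis(benzyloxy)-2-formylphenyl]acetate | COC(=O)Cc1cc(OCc2ccccc2)cc(OCc2ccccc2)c1C=O
F5 | step 4 | 2,4-bis(benzyloxy)-6-(2-methoxy-2-oxoethyl)benzoic acid | COC(=O)Cc1cc(OCc2ccccc2)cc(OCc2ccccc2)c1C(=O)O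
F6 | step 12 | 2,4-bis(benzyloxy)-6-[(2-pentyl-1,3-dioxolan-2-yl)methyl]benzoyl chloride | CCCCCC1(Cc2cc(OCc3ccccc3)cc(OCc3ccccc3)c2C(=O)Cl)OCCO1
F7 | step 2 | 3,5-bis(benzyloxy)-2-bromophenol | Oc1cc(OCc2ccccc2)cc(OCc2ccccc2)c1Br
F8 | step 2 | [3,5-bis(benzyloxy)-2-bromophenoxy]trimethylsilane | C[Si](C)(C)Oc1cc(OCc2ccccc2)cc(OCc2ccccc2)c1Br
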